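(The numbers in the tables come from a simulation for substances that don't exist; noise was put on by code.)

The birch run at 5 °C ends at 35.1% of target with 0.5% of starting material left after 50.0 min, and from that pair I reckon what the flasks below can hold.

| flask | starting material | reagent | temperature | remark | time |
|---|---|---|---|---|---|
| cedar | 0.064 M | 3 equiv | −10 °C | run made earlier |  |
| larch | 0.064 M | 1.5 equiv | 5 °C | run made earlier |  |
| maple | 0.064 M | 6 equiv | −10 °C | run made earlier |  |
| birch | 0.096 M | 3 equiv | 5 °C | run made earlier |  |
| Sunday's | 0.064 M (fed, over 50 min) | 3.00 equiv |  | the addition at −25 °C, then warmed to 5 °C; the feed brings no volume worth counting | 1.0 h |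
| Friday's | 0.064 M | 3.00 equiv | 5 °C | everything together at the start | 1.0 h |
| Saturday's | 0.064 M | 3.00 equiv |  | everything together at the start at −25 °C, warmed to 5 °C at 50 min | 1.0 h |
| Monday's | 0.064 M (fed, over 50 min) | 3.00 equiv | 5 °C | all else is in the flask from the start; the feed brings no volume worth counting | 1.0 h |
| Tuesday's | 0.064 M (fed, over 12 min) | 3.00 equiv | 5 °C | all else is in the flask from the start; the feed brings no volume worth counting | 1.0 h |

| run | time / min | target / % | starting material / % |
|---|---|---|---|
| cedar | 6.00 | 8.7 | 59.3 |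
| cedar | 20.0 | 30.9 | 27.4 |
| cedar | 30.0 | 39.2 | 19.2 |
| cedar | 50.0 | 46.8 | 11.2 |
| cedar | 80.0 | 52.1 | 5.6 |
| cedar | 120 | 55.8 | 3.8 |
| larch | 6.00 | 5.4 | 68.3 |
| larch | 15.0 | 8.5 | 48.6 |
| larch | 20.0 | 9.5 | 42.6 |
| larch | 30.0 | 12.1 | 32.3 |
| larch | 40.0 | 11.8 | 26.1 |
| larch | 50.0 | 12.8 | 22.6 |
| maple | 8.00 | 31.5 | 26.1 |
| maple | 12.0 | 42.6 | 16.0 |
| maple | 15.0 | 48.2 | 11.7 |
| maple | 30.0 | 60.8 | 3.4 |
| maple | 40.0 | 63.4 | 2.3 |
| maple | 60.0 | 65.6 | 0.2 |
| maple | 120 | 66.1 | 0 |
| birch | 4.00 | 20.1 | 40.6 |
| birch | 8.00 | 26.9 | 23.2 |
| birch | 15.0 | 30.8 | 11.4 |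
| birch | 25.0 | 34.2 | 4.8 |
| birch | 50.0 | 35.1 | 0.5 |

(standard deviation of a reading: 0.5 percentage points)

- a reading or a percentage of target counts all its forms, free or not
- a reading of starting material is of its free form alone

* the flask with the highest amount of target, in percent of the starting material charged ("all alike" if they lie within 1.5 percentage points) (Sunday's / Friday's / Saturday's / Monday's / Tuesday's / all alike)
* final target, as a percentage of the starting material charged, in Sunday's
* final target, as a percentage of the starting material charged, in Friday's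
* final target, as a percentage of the starting material charged, in Saturday's
* final target, as a percentage of the starting material charged, in Monday's
* final target, as a percentage of the starting material charged, in Tuesday's

I follow one molecule of starting material to its fork, where it either becomes target or goes elsewhere, and I write the odds as target over everything else consumed. Birch reads 0.545 and larch, also at 5 °C but unfinished at 50.0 min, reads 0.198. Those odds stand in a ratio of 2.75, while c(reagent) as charged stands in a ratio of 3.00 and c(starting material) differs between the two runs as well, and as an assumption of mine I let the odds scale with c(reagent). At Friday's charge they become 0.363, which gives the warm fork chance, the selectivity of a molecule spent at 5 °C with this charge, of 26.7%.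

That chance is my estimated floor for a finished Saturday's, since cedar at −10 °C reads 58.0% per molecule consumed, a better chance than the warm one. For the ceiling, I allow Saturday's cold stretch of 50 min no more target than cedar held at 50.0 min, which is 46.8%, as −25 °C is colder than −10 °C. I then send the remainder through the warm fork, which gives 61.0%. Friday's, held at 5 °C throughout, should sit near the floor.

The forecast names Saturday's as best, at 52% (range 41% to 63%), inside my bracket, with Friday's at 30%, Sunday's at 40%, Monday's at 31% and Tuesday's at 31%, and it holds that “Saturday's cold batch converts most material selectively”.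

The flasks give 24.4% for Sunday's, 28.5% for Friday's, 30.5% for Saturday's, 26.2% for Monday's and 28.4% for Tuesday's, so Saturday's leads.

    reagent + intermediate A ⇌ intermediate B (K = 16.0 M⁻¹, k = 0.0320 M⁻¹ s⁻¹, Ea = 52.0 kJ mol⁻¹, ΔH = −90.0 kJ mol⁻¹)
    starting material + reagent ⇌ intermediate C (K = 0.740 M⁻¹, k = 0.0280 M⁻¹ s⁻¹, Ea = 61.0 kJ mol⁻¹, ΔH = −87.0 kJ mol⁻¹)
    starting material + reagent → intermediate A (k = 0.00930 M⁻¹ s⁻¹, Ea = 53.0 kJ mol⁻¹)
    reagent + intermediate C → target (k = 0.0440 M⁻¹ s⁻¹, Ea = 52.0 kJ mol⁻¹)
    intermediate B → side product B (k = 6.80 × 10⁻⁴ s⁻¹, Ea = 91.0 kJ mol⁻¹)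
    starting material + target ⇌ idle adduct, settled at all times (K = 6.60 M⁻¹, ΔH = −31.0 kJ mol⁻¹)
    intermediate A → side product A (k = 0.00110 s⁻¹, Ea = 85.0 kJ mol⁻¹)
    (constants at 5 °C)

Saturday's lands 3.8 percentage points above my floor and 22 points below the forecast, and at 1.00 h it still holds 22.6% of starting material, 12.5% of intermediate A and 16.1% of intermediate B. Friday's, with 1.40% of starting material left, stands 1.8 points above the same 26.7%. The neighbour is Sunday's flask read at 4.0 h: starting material stands at 0%, so I hold it against the warm fork chance of 26.7%, and it gives 32.1% of target, 5.4 points above that chance, with side product A at 37.7%.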